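**Retrosynthetic overview**
- The target comes from its penta-O-benzyl ether, and that from a bis(flavan-4-ol); the two C4 ketones are unveiled last so the epimerisable 2'',3''-cis half never meets base.
- Both pyran rings are closed together by intramolecular SNAr of the C2–O and C2''–O alkoxides onto 2-fluoroaryl rings, with retention at C2 and C2''.
- Both A rings are attached by aryl-metal addition to a 2,3-disubstituted succinaldehyde (C4 and C4'').
- The four stereocentres come from two auxiliary-controlled intermolecular aldol reactions on a succinate: an anti-aldol with 4-methoxybenzaldehyde (C2–C3, future trans ring) and a syn-aldol with 4-(benzyloxy)benzaldehyde (C2''–C3'', future cis ring). The central C3–C3'' bond is the succinate C–C bond.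
- Ring order: all aromatic rings are bought; no ring is formed until both pyran rings close in one late step.

Assumption: the target is read as the (2S,3R,2''S,3''S) isomer (unprimed locants = 4-methoxyphenyl flavanone half, double-primed = 4-hydroxyphenyl half), and these locants are used for the same carbons in the acyclic precursors.

**Route**

Step 1
Reactants: 1 succinic anhydride; 2 allyl alcohol
Product: 3 4-(allyloxy)-4-oxobutanoic acid
Conditions: Et3N, DMAP (cat.), CH2Cl2, 0 °C → rt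
Reagents that add atoms: none
Why: Alcoholysis of the cyclic anhydride stops at the half-ester and so differentiates the two succinate termini.

Step 2
Reactants: 3 4-(allyloxy)-4-oxobutanoic acid; 4 (4S)-4-benzyl-1,3-oxazolidin-2-one
Product: 6 allyl 4-[(4S)-4-benzyl-2-oxo-1,3-oxazolidin-3-yl]-4-oxobutanoate, via mixed pivalic anhydride 5 (not isolated)
Conditions: PivCl, Et3N, THF, −20 °C; then 4, LiCl, −20 °C → rt
Reagents that add atoms: none
Why: N-acylation of the Evans auxiliary through the mixed anhydride, which is attacked at the unhindered succinyl carbonyl.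

Step 3
Reactants: 6 allyl 4-[(4S)-4-benzyl-2-oxo-1,3-oxazolidin-3-yl]-4-oxobutanoate; 7 4-methoxybenzaldehyde
Product: 9 allyl (3R,4S)-3-{[(4S)-4-benzyl-2-oxo-1,3-oxazolidin-3-yl]carbonyl}-4-hydroxy-4-(4-methoxyphenyl)butanoate, via trimethylsilyl ether 8 (not isolated)
Conditions: MgCl2 (0.2 equiv), Et3N, TMSCl, EtOAc, 23 °C; then 1 M HCl, THF, 0 °C
Reagents that add atoms: none
Why: Evans MgCl2-catalysed direct anti-aldol reaction, in which the Mg-chelated Z-enolate of the imide reacts through a boat transition state on the face away from the benzyl group (the face used in Evans alkylations), setting C3 as R and the carbinol C2 as S (anti).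

Step 4
Reactants: 9 anti-aldol alcohol
Product: 10 allyl (3R,4S)-3-{[(4S)-4-benzyl-2-oxo-1,3-oxazolidin-3-yl]carbonyl}-4-{[tert-butyl(dimethyl)silyl]oxy}-4-(4-methoxyphenyl)butanoate
Conditions: TBSOTf, 2,6-lutidine, CH2Cl2, −78 → 0 °C
Reagents that add atoms: tert-butyldimethylsilyl trifluoromethanesulfonate (TBSOTf), `CC(C)(C)[Si](C)(C)OS(=O)(=O)C(F)(F)F`
Why: O-silylation with a silyl triflate and a hindered base protects the future ring oxygen and blocks lactonisation and retro-aldol cleavage.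

Step 5
Reactants: 10 silyl ether allyl ester
Product: 11 (3R,4S)-3-{[(4S)-4-benzyl-2-oxo-1,3-oxazolidin-3-yl]carbonyl}-4-{[tert-butyl(dimethyl)silyl]oxy}-4-(4-methoxyphenyl)butanoic acid
Conditions: Pd(PPh3)4 (5 mol%), N-methylaniline, THF, rt
Reagents that add atoms: none
Why: Tsuji–Trost deallylation under neutral conditions frees the acid without touching the imide, the silyl ether or the stereocentres.

Step 6
Reactants: 11 imide acid; 4 (4S)-4-benzyl-1,3-oxazolidin-2-one
Product: 13 (2R)-1,4-bis[(4S)-4-benzyl-2-oxo-1,3-oxazolidin-3-yl]-2-[(S)-{[tert-butyl(dimethyl)silyl]oxy}(4-methoxyphenyl)methyl]butane-1,4-dione, via mixed pivalic anhydride 12 (not isolated)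
Conditions: PivCl, Et3N, THF, −20 °C; then 4, LiCl, −20 °C → rt
Reagents that add atoms: none
Why: A second N-acylation of the same auxiliary via the mixed anhydride turns the former ester terminus into an enolisable CH2 imide, while the α-branched imide is left alone.

Step 7
Reactants: 13 bis-imide; 14 4-(benzyloxy)benzaldehyde
Product: 16 (2R,3S)-1,4-bis[(4S)-4-benzyl-2-oxo-1,3-oxazolidin-3-yl]-2-[(S)-{[tert-butyl(dimethyl)silyl]oxy}(4-methoxyphenyl)methyl]-3-[(S)-[4-(benzyloxy)phenyl](hydroxy)methyl]butane-1,4-dione, via Z dibutylboron enolate 15 (not isolated)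
Conditions: Bu2BOTf, iPr2NEt, CH2Cl2, 0 °C; then 14, −78 → 0 °C; pH 7 buffer, MeOH, 30% H2O2, 0 °C
Reagents that add atoms: none
Why: Evans boron syn-aldol reaction, in which only the CH2 imide arm can form the Z-boron enolate and its Zimmerman–Traxler chair (aldehyde opposite the auxiliary benzyl group) sets C3'' as S and C2'' as S under auxiliary control.

Step 8
Reactants: 16 syn-aldol alcohol
Product: 17 (2R,3S)-1,4-bis[(4S)-4-benzyl-2-oxo-1,3-oxazolidin-3-yl]-2-[(S)-{[tert-butyl(dimethyl)silyl]oxy}(4-methoxyphenyl)methyl]-3-[(S)-[4-(benzyloxy)phenyl]{[tert-butyl(dimethyl)silyl]oxy}methyl]butane-1,4-dione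
Conditions: TBSOTf, 2,6-lutidine, CH2Cl2, −78 → 0 °C (directly after step 7)
Reagents that add atoms: tert-butyldimethylsilyl trifluoromethanesulfonate (TBSOTf), `CC(C)(C)[Si](C)(C)OS(=O)(=O)C(F)(F)F`
Why: Prompt O-silylation prevents the γ-hydroxy imide from lactonising onto the neighbouring imide and protects the second future ring oxygen.

Step 9
Reactants: 17 bis-silyl bis-imide
Product: 18 (2S,3R)-2-[(S)-{[tert-butyl(dimethyl)silyl]oxy}(4-methoxyphenyl)methyl]-3-[(S)-[4-(benzyloxy)phenyl]{[tert-butyl(dimethyl)silyl]oxy}methyl]butane-1,4-diol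
Conditions: LiBH4, MeOH (2.5 equiv), THF, 0 °C → rt
Reagents that add atoms: none
Why: Reductive cleavage of both N-acyloxazolidinones by hydride attack at the exocyclic carbonyls gives the 1,4-diol and returns the auxiliary (the descriptors change only through priority changes, not through any change in space).

Step 10
Reactants: 18 diol
Product: 19 (2R,3S)-2-[(S)-{[tert-butyl(dimethyl)silyl]oxy}(4-methoxyphenyl)methyl]-3-[(S)-[4-(benzyloxy)phenyl]{[tert-butyl(dimethyl)silyl]oxy}methyl]butanedial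
Conditions: (COCl)2, DMSO, CH2Cl2, −78 °C; then iPr2NEt, −78 → −30 °C; used crude
Reagents that add atoms: none
Why: Swern oxidation activates both hydroxyls before base is added, so the dialdehyde forms without the lactol and lactone that stepwise oxidants give with 1,4-diols, and the cold hindered-amine work-up avoids α-epimerisation.

Step 11
Reactants: 20 1,3,5-trifluorobenzene; 21 benzyl alcohol
Product: 23 1,3-bis(benzyloxy)-5-fluorobenzene, via sodium benzyloxide 22 (not isolated)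
Conditions: 21 (2.1 equiv), NaH, DMF, 0 °C; then 20, 0 → 80 °C
Reagents that add atoms: none
Why: Two successive SNAr displacements of fluoride, the third being slower because each benzyloxy group is less electron-withdrawing than the fluorine it replaces.

Step 12
Reactants: 19 dialdehyde; 23 1,3-bis(benzyloxy)-5-fluorobenzene
Product: 26 1,4-bis[2,4-bis(benzyloxy)-6-fluorophenyl]-2-[(S)-{[tert-butyl(dimethyl)silyl]oxy}(4-methoxyphenyl)methyl]-3-[(S)-[4-(benzyloxy)phenyl]{[tert-butyl(dimethyl)silyl]oxy}methyl]butane-1,4-diol (backbone C2/C3 as in 19; epimer mixture at C1/C4), via aryllithium 24 (not isolated), via arylmagnesium bromide 25 (not isolated)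
Conditions: 23 (5 equiv), n-BuLi, THF, −78 °C; MgBr2·OEt2, −78 °C; then 19, −78 → 0 °C; aq. NH4Cl
Reagents that add atoms: none
Why: Directed ortho-lithiation at the carbon flanked by F and OBn, transmetalation to the less basic Grignard reagent and Grignard 1,2-addition to both aldehydes install the two A rings; the new carbinol centres form unselectively but become ketones in step 15.

Step 13
Reactants: 26 bis-silyl bis-carbinol
Product: 27 1,4-bis[2,4-bis(benzyloxy)-6-fluorophenyl]-2-[(S)-hydroxy(4-methoxyphenyl)methyl]-3-[(S)-[4-(benzyloxy)phenyl](hydroxy)methyl]butane-1,4-diol (epimer mixture at C1/C4)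
Conditions: TBAF, THF, 0 °C → rt
Reagents that add atoms: none
Why: Fluoride-mediated desilylation frees the C2 and C2'' hydroxyls, and nothing else in the molecule reacts with fluoride at room temperature.

Step 14
Reactants: 27 tetraol
Product: 28 5,7-bis(benzyloxy)-3-{5,7-bis(benzyloxy)-2-[4-(benzyloxy)phenyl]-4-hydroxychroman-3-yl}-2-(4-methoxyphenyl)chroman-4-ol (2,3-trans; 2'',3''-cis; epimer mixture at C4/C4'')
Conditions: NaH (6 equiv), DMF, 0 → 60 °C
Reagents that add atoms: none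
Why: Double intramolecular SNAr (six-membered ring closure preferred over the seven-membered alternatives) of the C2 and C2'' alkoxides on the fluoroarenes leaves the C–O bonds at C2 and C2'' intact, so the anti-aldol pair becomes the 2,3-trans ring and the syn-aldol pair the 2'',3''-cis ring, and with no carbonyl present nothing can epimerise.

Step 15
Reactants: 28 bis(flavan-4-ol)
Product: 29 (2S,3R)-5,7-bis(benzyloxy)-3-{(2S,3S)-5,7-bis(benzyloxy)-2-[4-(benzyloxy)phenyl]-4-oxochroman-3-yl}-2-(4-methoxyphenyl)chroman-4-one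
Conditions: Dess–Martin periodinane, NaHCO3, CH2Cl2, 0 °C → rt
Reagents that add atoms: none
Why: Dess–Martin oxidation of both benzylic alcohols under buffered, essentially neutral conditions gives the diketone without enolising C3 or the contra-thermodynamic cis C3''.

Step 16
Reactants: 29 penta-O-benzyl biflavanone
Product: 30 (2S,3R)-5,7-dihydroxy-3-[(2S,3S)-5,7-dihydroxy-2-(4-hydroxyphenyl)-4-oxochroman-3-yl]-2-(4-methoxyphenyl)chroman-4-one (CNP0196568.6)
Conditions: H2 (1 atm), 10% Pd/C, EtOAc–MeOH, rt, stopped at full debenzylation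
Reagents that add atoms: none
Why: Catalytic hydrogenolysis removes the five benzyl ethers under neutral conditions, leaving the methyl ether, the vinylogous-ester carbonyls and the ring C2–O bonds, and touching no stereocentre.

**Compound list**

1 | succinic anhydride | `O=C1CCC(=O)O1` | starting material
2 | allyl alcohol (prop-2-en-1-ol) | `C=CCO` | starting material
3 | 4-(allyloxy)-4-oxobutanoic acid | `OC(=O)CCC(=O)OCC=C` | intermediate
4 | (4S)-4-benzyl-1,3-oxazolidin-2-one | `O=C1N[C@@H](Cc2ccccc2)CO1` | starting material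
5 | allyl 4-oxo-4-(pivaloyloxy)butanoate (mixed anhydride; not isolated) | `C=CCOC(=O)CCC(=O)OC(=O)C(C)(C)C` | intermediate
6 | allyl 4-[(4S)-4-benzyl-2-oxo-1,3-oxazolidin-3-yl]-4-oxobutanoate | `C=CCOC(=O)CCC(=O)N1[C@@H](Cc2ccccc2)COC1=O` | intermediate
7 | 4-methoxybenzaldehyde | `COc1ccc(C=O)cc1` | starting material
8 | allyl (3R,4S)-3-{[(4S)-4-benzyl-2-oxo-1,3-oxazolidin-3-yl]carbonyl}-4-(4-methoxyphenyl)-4-(trimethylsilyloxy)butanoate (not isolated) | `COc1ccc(cc1)[C@@H](O[Si](C)(C)C)[C@H](C(=O)N1[C@@H](Cc2ccccc2)COC1=O)CC(=O)OCC=C` | intermediate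
9 | allyl (3R,4S)-3-{[(4S)-4-benzyl-2-oxo-1,3-oxazolidin-3-yl]carbonyl}-4-hydroxy-4-(4-methoxyphenyl)butanoate | `COc1ccc(cc1)[C@@H](O)[C@H](C(=O)N1[C@@H](Cc2ccccc2)COC1=O)CC(=O)OCC=C` | intermediate
10 | allyl (3R,4S)-3-{[(4S)-4-benzyl-2-oxo-1,3-oxazolidin-3-yl]carbonyl}-4-{[tert-butyl(dimethyl)silyl]oxy}-4-(4-methoxyphenyl)butanoate | `COc1ccc(cc1)[C@@H](O[Si](C)(C)C(C)(C)C)[C@H](C(=O)N1[C@@H](Cc2ccccc2)COC1=O)CC(=O)OCC=C` | intermediate
11 | (3R,4S)-3-{[(4S)-4-benzyl-2-oxo-1,3-oxazolidin-3-yl]carbonyl}-4-{[tert-butyl(dimethyl)silyl]oxy}-4-(4-methoxyphenyl)butanoic acid | `COc1ccc(cc1)[C@@H](O[Si](C)(C)C(C)(C)C)[C@H](C(=O)N1[C@@H](Cc2ccccc2)COC1=O)CC(=O)O` | intermediate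
12 | mixed pivalic anhydride of acid 11 (not isolated) | `COc1ccc(cc1)[C@@H](O[Si](C)(C)C(C)(C)C)[C@H](C(=O)N1[C@@H](Cc2ccccc2)COC1=O)CC(=O)OC(=O)C(C)(C)C` | intermediate
13 | (2R)-1,4-bis[(4S)-4-benzyl-2-oxo-1,3-oxazolidin-3-yl]-2-[(S)-{[tert-butyl(dimethyl)silyl]oxy}(4-methoxyphenyl)methyl]butane-1,4-dione | `COc1ccc(cc1)[C@@H](O[Si](C)(C)C(C)(C)C)[C@H](C(=O)N1[C@@H](Cc2ccccc2)COC1=O)CC(=O)N1[C@@H](Cc2ccccc2)COC1=O` | intermediate
14 | 4-(benzyloxy)benzaldehyde | `O=Cc1ccc(OCc2ccccc2)cc1` | starting material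
15 | Z dibutylboron enolate of 13, formed at the CH2–C(=O)N arm (not isolated) | `COc1ccc(cc1)[C@@H](O[Si](C)(C)C(C)(C)C)[C@H](C(=O)N1[C@@H](Cc2ccccc2)COC1=O)/C=C(\OB(CCCC)CCCC)N1[C@@H](Cc2ccccc2)COC1=O` | intermediate
16 | (2R,3S)-1,4-bis[(4S)-4-benzyl-2-oxo-1,3-oxazolidin-3-yl]-2-[(S)-{[tert-butyl(dimethyl)silyl]oxy}(4-methoxyphenyl)methyl]-3-[(S)-[4-(benzyloxy)phenyl](hydroxy)methyl]butane-1,4-dione | `COc1ccc(cc1)[C@@H](O[Si](C)(C)C(C)(C)C)[C@H](C(=O)N1[C@@H](Cc2ccccc2)COC1=O)[C@H](C(=O)N1[C@@H](Cc2ccccc2)COC1=O)[C@H](O)c1ccc(OCc2ccccc2)cc1` | intermediate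
17 | (2R,3S)-1,4-bis[(4S)-4-benzyl-2-oxo-1,3-oxazolidin-3-yl]-2-[(S)-{[tert-butyl(dimethyl)silyl]oxy}(4-methoxyphenyl)methyl]-3-[(S)-[4-(benzyloxy)phenyl]{[tert-butyl(dimethyl)silyl]oxy}methyl]butane-1,4-dione | `COc1ccc(cc1)[C@@H](O[Si](C)(C)C(C)(C)C)[C@H](C(=O)N1[C@@H](Cc2ccccc2)COC1=O)[C@H](C(=O)N1[C@@H](Cc2ccccc2)COC1=O)[C@H](O[Si](C)(C)C(C)(C)C)c1ccc(OCc2ccccc2)cc1` | intermediate
18 | (2S,3R)-2-[(S)-{[tert-butyl(dimethyl)silyl]oxy}(4-methoxyphenyl)methyl]-3-[(S)-[4-(benzyloxy)phenyl]{[tert-butyl(dimethyl)silyl]oxy}methyl]butane-1,4-diol | `COc1ccc(cc1)[C@@H](O[Si](C)(C)C(C)(C)C)[C@H](CO)[C@H](CO)[C@H](O[Si](C)(C)C(C)(C)C)c1ccc(OCc2ccccc2)cc1` | intermediate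
19 | (2R,3S)-2-[(S)-{[tert-butyl(dimethyl)silyl]oxy}(4-methoxyphenyl)methyl]-3-[(S)-[4-(benzyloxy)phenyl]{[tert-butyl(dimethyl)silyl]oxy}methyl]butanedial | `COc1ccc(cc1)[C@@H](O[Si](C)(C)C(C)(C)C)[C@H](C=O)[C@H](C=O)[C@H](O[Si](C)(C)C(C)(C)C)c1ccc(OCc2ccccc2)cc1` | intermediate
20 | 1,3,5-trifluorobenzene | `Fc1cc(F)cc(F)c1` | starting material
21 | benzyl alcohol | `OCc1ccccc1` | starting material
22 | sodium benzyloxide (not isolated) | `[Na+].[O-]Cc1ccccc1` | intermediate
23 | 1,3-bis(benzyloxy)-5-fluorobenzene | `Fc1cc(OCc2ccccc2)cc(OCc2ccccc2)c1` | intermediate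
24 | [2,4-bis(benzyloxy)-6-fluorophenyl]lithium (not isolated) | `[Li]c1c(F)cc(OCc2ccccc2)cc1OCc1ccccc1` | intermediate
25 | [2,4-bis(benzyloxy)-6-fluorophenyl]magnesium bromide (not isolated) | `Br[Mg]c1c(F)cc(OCc2ccccc2)cc1OCc1ccccc1` | intermediate
26 | 1,4-bis[2,4-bis(benzyloxy)-6-fluorophenyl]-2-[(S)-{[tert-butyl(dimethyl)silyl]oxy}(4-methoxyphenyl)methyl]-3-[(S)-[4-(benzyloxy)phenyl]{[tert-butyl(dimethyl)silyl]oxy}methyl]butane-1,4-diol; backbone C2/C3 arranged as in 19; epimer mixture at C1/C4 | `COc1ccc(cc1)[C@@H](O[Si](C)(C)C(C)(C)C)[C@H](C(O)c1c(F)cc(OCc2ccccc2)cc1OCc1ccccc1)[C@H](C(O)c1c(F)cc(OCc2ccccc2)cc1OCc1ccccc1)[C@H](O[Si](C)(C)C(C)(C)C)c1ccc(OCc2ccccc2)cc1` | intermediate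
27 | 1,4-bis[2,4-bis(benzyloxy)-6-fluorophenyl]-2-[(S)-hydroxy(4-methoxyphenyl)methyl]-3-[(S)-[4-(benzyloxy)phenyl](hydroxy)methyl]butane-1,4-diol; backbone as in 19; epimer mixture at C1/C4 | `COc1ccc(cc1)[C@@H](O)[C@H](C(O)c1c(F)cc(OCc2ccccc2)cc1OCc1ccccc1)[C@H](C(O)c1c(F)cc(OCc2ccccc2)cc1OCc1ccccc1)[C@H](O)c1ccc(OCc2ccccc2)cc1` | intermediate
28 | 5,7-bis(benzyloxy)-3-{5,7-bis(benzyloxy)-2-[4-(benzyloxy)phenyl]-4-hydroxychroman-3-yl}-2-(4-methoxyphenyl)chroman-4-ol; 2,3-trans and 2'',3''-cis, arranged at C2/C3/C2''/C3'' as in 29; epimer mixture at C4/C4'' | `COc1ccc([C@H]2Oc3cc(OCc4ccccc4)cc(OCc4ccccc4)c3C(O)[C@@H]2[C@@H]2C(O)c3c(OCc4ccccc4)cc(OCc4ccccc4)cc3O[C@@H]2c2ccc(OCc3ccccc3)cc2)cc1` | intermediate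
29 | (2S,3R)-5,7-bis(benzyloxy)-3-{(2S,3S)-5,7-bis(benzyloxy)-2-[4-(benzyloxy)phenyl]-4-oxochroman-3-yl}-2-(4-methoxyphenyl)chroman-4-one | `COc1ccc([C@H]2Oc3cc(OCc4ccccc4)cc(OCc4ccccc4)c3C(=O)[C@@H]2[C@@H]2C(=O)c3c(OCc4ccccc4)cc(OCc4ccccc4)cc3O[C@@H]2c2ccc(OCc3ccccc3)cc2)cc1` | intermediate
30 | (2S,3R)-5,7-dihydroxy-3-[(2S,3S)-5,7-dihydroxy-2-(4-hydroxyphenyl)-4-oxochroman-3-yl]-2-(4-methoxyphenyl)chroman-4-one (CNP0196568.6) | `COc1ccc([C@H]2Oc3cc(O)cc(O)c3C(=O)[C@@H]2[C@@H]2C(=O)c3c(O)cc(O)cc3O[C@@H]2c2ccc(O)cc2)cc1` | target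

**Step count and risk**

Total steps: 16. Longest linear sequence: 15 steps (steps 1–10 and 12–16, from succinic anhydride); step 11 is a one-step side branch.

The three steps most likely to fail:

Step 12 (double aryl addition to the dialdehyde). After the first addition the alkoxide can close onto the second aldehyde as a lactolate and stall the reaction, and the basic organometallic can enolise the α-branched aldehydes and erode C3 or C3''. The fallback sets out from dialdehyde 19, with 23 as the aryl source. Aryllithium 24 is quenched with I2 (THF, −78 °C) to give 1,5-bis(benzyloxy)-3-fluoro-2-iodobenzene F2. F2 is then coupled with 19 under Nozaki–Hiyama–Kishi conditions (CrCl2 in excess, NiCl2 cat., DMF, rt). The organochromium reagent is non-basic and adds to aldehydes only, so both aldehydes are arylated without enolisation, and the sequence comes back to the route at 26.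

Step 14 (double SNAr on an unactivated fluoroarene). The ring carries no strongly electron-withdrawing group, so closure may need forcing conditions or stop after one ring. The fallback sets out from 26. Dess–Martin oxidation gives the diketone (2R,3S)-1,4-bis[2,4-bis(benzyloxy)-6-fluorophenyl]-2-[(S)-{[tert-butyl(dimethyl)silyl]oxy}(4-methoxyphenyl)methyl]-3-[(S)-[4-(benzyloxy)phenyl]{[tert-butyl(dimethyl)silyl]oxy}methyl]butane-1,4-dione F3. HF·pyridine (THF, 0 °C) then removes both silyl groups to give the bis(β-hydroxy ketone) (2R,3S)-1,4-bis[2,4-bis(benzyloxy)-6-fluorophenyl]-2-[(S)-hydroxy(4-methoxyphenyl)methyl]-3-[(S)-[4-(benzyloxy)phenyl](hydroxy)methyl]butane-1,4-dione F4. With the ortho-acyl group now activating each fluoride, K2CO3 in DMF at 0 °C effects both ring closures with retention at C2 and C2''. The reaction is stopped at conversion to limit retro-aldol cleavage and epimerisation of the cis half. This comes back to the route at 29 and bypasses 27 and 28.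

Step 9 (reductive removal of two hindered auxiliaries). Hydride may open the oxazolidinone rings (endocyclic attack) or stop after one imide. The fallback sets out from 17. LiOH/H2O2 (THF–H2O, 0 °C) cleaves both imides at the exocyclic carbonyl to give the diacid (2R,3S)-2-[(S)-{[tert-butyl(dimethyl)silyl]oxy}(4-methoxyphenyl)methyl]-3-[(S)-[4-(benzyloxy)phenyl]{[tert-butyl(dimethyl)silyl]oxy}methyl]butanedioic acid F1. BH3·SMe2 (THF, 0 °C → rt) then reduces F1 to the diol, coming back to the route at 18.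

**Further compounds**

F1 | step 9 | (2R,3S)-2-[(S)-{[tert-butyl(dimethyl)silyl]oxy}(4-methoxyphenyl)methyl]-3-[(S)-[4-(benzyloxy)phenyl]{[tert-butyl(dimethyl)silyl]oxy}methyl]butanedioic acid | `COc1ccc(cc1)[C@@H](O[Si](C)(C)C(C)(C)C)[C@H](C(=O)O)[C@H](C(=O)O)[C@H](O[Si](C)(C)C(C)(C)C)c1ccc(OCc2ccccc2)cc1`
F2 | step 12 | 1,5-bis(benzyloxy)-3-fluoro-2-iodobenzene | `Ic1c(F)cc(OCc2ccccc2)cc1OCc1ccccc1`
F3 | step 14 | (2R,3S)-1,4-bis[2,4-bis(benzyloxy)-6-fluorophenyl]-2-[(S)-{[tert-butyl(dimethyl)silyl]oxy}(4-methoxyphenyl)methyl]-3-[(S)-[4-(benzyloxy)phenyl]{[tert-butyl(dimethyl)silyl]oxy}methyl]butane-1,4-dione | `COc1ccc(cc1)[C@@H](O[Si](C)(C)C(C)(C)C)[C@H](C(=O)c1c(F)cc(OCc2ccccc2)cc1OCc1ccccc1)[C@H](C(=O)c1c(F)cc(OCc2ccccc2)cc1OCc1ccccc1)[C@H](O[Si](C)(C)C(C)(C)C)c1ccc(OCc2ccccc2)cc1`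
F4 | step 14 | (2R,3S)-1,4-bis[2,4-bis(benzyloxy)-6-fluorophenyl]-2-[(S)-hydroxy(4-methoxyphenyl)methyl]-3-[(S)-[4-(benzyloxy)phenyl](hydroxy)methyl]butane-1,4-dione | `COc1ccc(cc1)[C@@H](O)[C@H](C(=O)c1c(F)cc(OCc2ccccc2)cc1OCc1ccccc1)[C@H](C(=O)c1c(F)cc(OCc2ccccc2)cc1OCc1ccccc1)[C@H](O)c1ccc(OCc2ccccc2)cc1`
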